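**Assumption:** the target has no stereocentre and no stereogenic double bond, so "single enantiomer" is met by the achiral compound itself; the racemic intermediates on the way all converge on it.

## Retrosynthetic overview

1. 17 ⇐ 16 by hydrogenolysis of two aryl benzyl ethers (rings B and C are bought as benzyl ethers).
2. 16 ⇐ vinylogous ester 11 + acetal 13: a new redox-neutral aromatising benzylation forms the C2–CH2Ar bond and turns the carbocycle into aromatic ring A, with OMe and OH already differentiated by the enol ether.
3. 11 ⇐ symmetric dione 10 (mono enol ether) ⇐ enone 5 + dimethyl malonate (Michael/Claisen/decarboxylation; the ring A carbocycle is closed here).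
4. 5 ⇐ aldehyde 3 (Wittig) ⇐ 1 + allyl alcohol (Heck); these steps lay down the CH2CH2 bridge of the bibenzyl.
5. Ring order: B and C are purchased; ring A is closed as a cyclohexane-1,3-dione in step 3 and aromatised in step 6.

## Route

Step 1
Reactants: 1 1-(benzyloxy)-3-iodobenzene; 2 allyl alcohol (prop-2-en-1-ol)
Product: 3 3-[3-(benzyloxy)phenyl]propanal
Conditions: Pd(OAc)2 (3 mol %), n-Bu4NCl, NaHCO3, DMF, 45 °C
Reagents that add atoms: none
Why: Jeffery-type Heck arylation of allyl alcohol: aryl-Pd adds to the terminal alkene carbon, β-hydride elimination towards the carbinol carbon gives the enol, and this tautomerises to the 3-arylpropanal; the benzyl ether is inert.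

Step 2
Reactants: 3 3-[3-(benzyloxy)phenyl]propanal; 4 1-(triphenyl-λ5-phosphanylidene)propan-2-one
Product: 5 (E)-6-[3-(benzyloxy)phenyl]hex-3-en-2-one
Conditions: toluene, 80 °C
Reagents that add atoms: none
Why: Wittig olefination with a ketone-stabilised ylide is reliably E-selective with aliphatic aldehydes and gives the β-substituted methyl vinyl ketone needed for the annulation.

Step 3
Reactants: 5 (E)-6-[3-(benzyloxy)phenyl]hex-3-en-2-one; 6 dimethyl malonate
Product: 10 5-{2-[3-(benzyloxy)phenyl]ethyl}cyclohexane-1,3-dione, via Michael adduct 7 (not isolated), via cyclic keto ester 8 (not isolated), via cyclic keto acid 9 (not isolated)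
Conditions: NaOMe, MeOH, reflux; then aq NaOH, reflux; then HCl (pH 1), 80 °C
Reagents that add atoms: none
Why: Classic cyclohexane-1,3-dione synthesis: malonate Michael addition to the enone, intramolecular Claisen (Dieckmann-type) condensation of the methyl ketone enolate onto one ester, then saponification and decarboxylation of the β-keto acid; the benzyl ether tolerates all three stages.

Step 4
Reactants: 10 5-{2-[3-(benzyloxy)phenyl]ethyl}cyclohexane-1,3-dione
Product: 11 5-{2-[3-(benzyloxy)phenyl]ethyl}-3-methoxycyclohex-2-en-1-one (racemic)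
Conditions: MeOH, p-TsOH·H2O (5 mol %), 3 Å MS, reflux
Reagents that add atoms: methanol CO
Why: Acid-catalysed enol etherification of a cyclic 1,3-diketone (vinylogous Fischer esterification); 10 is symmetric, so only one mono-methyl ether exists, and the reaction stops there because the vinylogous ester carbonyl is unreactive; the C5 stereocentre created is racemic and is erased in step 6.

Step 5
Reactants: 12 4-(benzyloxy)benzaldehyde
Product: 13 1-(benzyloxy)-4-(dimethoxymethyl)benzene
Conditions: HC(OMe)3 (neat), p-TsOH·H2O (1 mol %), rt; K2CO3 quench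
Reagents that add atoms: trimethyl orthoformate COC(OC)OC
Why: Acid-catalysed acetalisation of an aromatic aldehyde with an orthoformate, which serves as both methoxy source and water scavenger.

Step 6
Reactants: 11 5-{2-[3-(benzyloxy)phenyl]ethyl}-3-methoxycyclohex-2-en-1-one; 13 1-(benzyloxy)-4-(dimethoxymethyl)benzene
Product: 16 2-[4-(benzyloxy)benzyl]-5-{2-[3-(benzyloxy)phenyl]ethyl}-3-methoxyphenol, via methoxybenzyl adduct 14 (not isolated), via arylidene dienone 15 (not isolated)
Conditions: 13 (1.5 equiv), TMSOTf (10 mol %), toluene, −40 → 0 °C; then KOtBu (4 equiv), t-BuOH–DMSO, 50 °C, argon; 1 M HCl work-up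
Reagents that add atoms: none
Why: Proposed new method: redox-neutral aromatising benzylation of a cyclohexane-1,3-dione mono-enol ether — (i) TMSOTf ionises acetal 13 to the aryl oxocarbenium ion, which is attacked by C2 of 11 (the β-carbon of its enol ether and the only C-nucleophilic site of the neutral push–pull alkene; O-attack is reversible), and loss of H-2 restores the vinylogous ester to give 14; (ii) KOtBu deprotonates C4, the dienolate expels methoxide (vinylogous E1cB) to the cross-conjugated 2-arylidene dienone 15, a non-aromatic isomer of 16, and prototropic shifts (H-5 to the exocyclic carbon through the aryl-terminated pentadienyl anion, H-6 to oxygen) funnel the material irreversibly to the phenoxide, so the ring's own C–H bonds supply the hydride equivalent that turns the acetal carbon into the benzylic CH2, and the enol ether fixes both the C2 regiochemistry and the OMe/OH differentiation with no directing or protecting group on ring A; closest known reaction types: Lewis-acid addition of enol ethers to acetals (Mukaiyama/Isler type), Knoevenagel condensation of cyclic 1,3-diones, and the base-, acid- or Rh-mediated isoaromatisation of 2-arylidene-1-tetralones and 6-arylidenecyclohex-2-enones to benzyl-naphthols and benzyl-phenols, which has not been shown at C2 of a 3-alkoxy-enone to give a 2-benzylresorcinol monoether.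

Step 7
Reactants: 16 2-[4-(benzyloxy)benzyl]-5-{2-[3-(benzyloxy)phenyl]ethyl}-3-methoxyphenol
Product: 17 2-(4-hydroxybenzyl)-5-[2-(3-hydroxyphenyl)ethyl]-3-methoxyphenol
Conditions: H2 (1 atm), 10 % Pd/C, EtOAc–MeOH, rt
Reagents that add atoms: none
Why: Pd-catalysed hydrogenolysis of aryl benzyl ethers; the diarylmethane and bibenzyl C–C bonds, the methyl ether and the arenes are inert at 1 atm and room temperature.

## Compound list

1 | 1-(benzyloxy)-3-iodobenzene | Ic1cccc(OCc2ccccc2)c1 | starting material
2 | allyl alcohol (prop-2-en-1-ol) | C=CCO | starting material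
3 | 3-[3-(benzyloxy)phenyl]propanal | O=CCCc1cccc(OCc2ccccc2)c1 | intermediate
4 | 1-(triphenyl-λ5-phosphanylidene)propan-2-one | CC(=O)C=P(c1ccccc1)(c1ccccc1)c1ccccc1 | starting material
5 | (E)-6-[3-(benzyloxy)phenyl]hex-3-en-2-one | CC(=O)/C=C/CCc1cccc(OCc2ccccc2)c1 | intermediate
6 | dimethyl malonate | COC(=O)CC(=O)OC | starting material
7 | Michael adduct: dimethyl 2-{1-[3-(benzyloxy)phenyl]-5-oxohexan-3-yl}propanedioate (racemic; not isolated) | COC(=O)C(C(=O)OC)C(CCc1cccc(OCc2ccccc2)c1)CC(C)=O | intermediate
8 | cyclic keto ester: methyl 6-{2-[3-(benzyloxy)phenyl]ethyl}-2,4-dioxocyclohexane-1-carboxylate (racemic, epimer/enol mixture; not isolated) | COC(=O)C1C(CCc2cccc(OCc3ccccc3)c2)CC(=O)CC1=O | intermediate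
9 | cyclic keto acid: 6-{2-[3-(benzyloxy)phenyl]ethyl}-2,4-dioxocyclohexane-1-carboxylic acid (racemic; not isolated) | OC(=O)C1C(CCc2cccc(OCc3ccccc3)c2)CC(=O)CC1=O | intermediate
10 | 5-{2-[3-(benzyloxy)phenyl]ethyl}cyclohexane-1,3-dione (achiral) | O=C1CC(=O)CC(CCc2cccc(OCc3ccccc3)c2)C1 | intermediate
11 | 5-{2-[3-(benzyloxy)phenyl]ethyl}-3-methoxycyclohex-2-en-1-one (racemic) | COC1=CC(=O)CC(CCc2cccc(OCc3ccccc3)c2)C1 | intermediate
12 | 4-(benzyloxy)benzaldehyde | O=Cc1ccc(OCc2ccccc2)cc1 | starting material
13 | 1-(benzyloxy)-4-(dimethoxymethyl)benzene | COC(OC)c1ccc(OCc2ccccc2)cc1 | intermediate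
14 | methoxybenzyl adduct: 5-{2-[3-(benzyloxy)phenyl]ethyl}-2-{[4-(benzyloxy)phenyl](methoxy)methyl}-3-methoxycyclohex-2-en-1-one (racemic diastereomer mixture; not isolated) | COC1=C(C(OC)c2ccc(OCc3ccccc3)cc2)C(=O)CC(CCc2cccc(OCc3ccccc3)c2)C1 | intermediate
15 | arylidene dienone: 2-[4-(benzyloxy)benzylidene]-5-{2-[3-(benzyloxy)phenyl]ethyl}-3-methoxycyclohex-3-en-1-one (racemic, E/Z mixture; not isolated) | COC1=CC(CCc2cccc(OCc3ccccc3)c2)CC(=O)C1=Cc1ccc(OCc2ccccc2)cc1 | intermediate
16 | 2-[4-(benzyloxy)benzyl]-5-{2-[3-(benzyloxy)phenyl]ethyl}-3-methoxyphenol | COc1cc(CCc2cccc(OCc3ccccc3)c2)cc(O)c1Cc1ccc(OCc2ccccc2)cc1 | intermediate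
17 | 2-(4-hydroxybenzyl)-5-[2-(3-hydroxyphenyl)ethyl]-3-methoxyphenol (CNP0112925.0, achiral) | COc1cc(CCc2cccc(O)c2)cc(O)c1Cc1ccc(O)cc1 | target

## Step count and risks

Total step count: 7. Longest linear sequence: 6 (steps 1, 2, 3, 4, 6, 7; acetal 13 is made in one side step).

The three steps most likely to fail are step 6, step 1 and step 3.

Step 6 is the proposed new step and the main risk. Its weak points are:
- capture of the benzylic cation from 14 by a second molecule of 11 (countered by the excess of 13 and the low temperature of the acid stage);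
- Friedel–Crafts over-alkylation of 16 if it forms while oxocarbenium ion is still present (countered by destroying all acid with KOtBu before aromatisation);
- a tautomerisation that stalls at 15 or diverts to Michael oligomers.

The fallback uses only known chemistry; it sets out from dione 10 (with aldehyde 12) and comes back to the route at 16. Organocatalytic three-component reductive alkylation of 10 with 12 and Hantzsch ester (L-proline cat., CH2Cl2, rt) gives 2-[4-(benzyloxy)benzyl]-5-{2-[3-(benzyloxy)phenyl]ethyl}cyclohexane-1,3-dione F1. Acid-catalysed enol etherification (MeOH, p-TsOH, reflux) then gives 2-[4-(benzyloxy)benzyl]-5-{2-[3-(benzyloxy)phenyl]ethyl}-3-methoxycyclohex-2-en-1-one F2. Pd(II)-catalysed aerobic dehydrogenation of the cyclohexenone (Pd(TFA)2, 2-(dimethylamino)pyridine, p-TsOH, O2, DMSO, 80 °C) aromatises it to 16. Here an external reductant and an external oxidant replace the internal hydrogen shift.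

Step 1 can give the branched 2-arylpropanal, cinnamyl-type products or aldol self-condensation of 3 under the basic Heck conditions. The fallback sets out from 1 and comes back at 3. It replaces the Heck reaction with an sp2–sp3 Suzuki–Miyaura coupling of 1 with commercial potassium [2-(1,3-dioxolan-2-yl)ethyl]trifluoroborate (Pd(OAc)2/RuPhos, K2CO3, toluene–H2O, 85 °C), which gives 2-{2-[3-(benzyloxy)phenyl]ethyl}-1,3-dioxolane F3. Mild hydrolysis (1 M HCl, THF, rt) releases aldehyde 3.

Step 3 runs three operations in one pot; γ-deprotonation of enone 5, incomplete Claisen closure or a sluggish decarboxylation can erode the yield. The fallback sets out from 5 and comes back at 10. A Mukaiyama–Michael addition of 1-(tert-butyldimethylsilyloxy)-1-methoxyethene to 5 (TiCl4, CH2Cl2, −78 °C, aqueous work-up) gives methyl 3-{2-[3-(benzyloxy)phenyl]ethyl}-5-oxohexanoate F4. KOtBu in THF (0 °C → rt) closes this δ-keto ester by intramolecular Claisen condensation directly to 10, with no ester hydrolysis or decarboxylation needed.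

## Further compounds

F1 | step 6 | 2-[4-(benzyloxy)benzyl]-5-{2-[3-(benzyloxy)phenyl]ethyl}cyclohexane-1,3-dione | O=C1CC(CCc2cccc(OCc3ccccc3)c2)CC(=O)C1Cc1ccc(OCc2ccccc2)cc1
F2 | step 6 | 2-[4-(benzyloxy)benzyl]-5-{2-[3-(benzyloxy)phenyl]ethyl}-3-methoxycyclohex-2-en-1-one (racemic) | COC1=C(Cc2ccc(OCc3ccccc3)cc2)C(=O)CC(CCc2cccc(OCc3ccccc3)c2)C1
F3 | step 1 | 2-{2-[3-(benzyloxy)phenyl]ethyl}-1,3-dioxolane | C1COC(CCc2cccc(OCc3ccccc3)c2)O1
F4 | step 3 | methyl 3-{2-[3-(benzyloxy)phenyl]ethyl}-5-oxohexanoate (racemic) | COC(=O)CC(CCc1cccc(OCc2ccccc2)c1)CC(C)=O
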